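## Retrosynthetic overview

- **Feature.** In the flavone etherified at C6'' (rings A'', C'', B''), ring A'' is a phloroglucinol. Its C6'' carries the diaryl-ether oxygen between the oxygenated C5'' and C7''. C5''–C6''–C7'' therefore maps onto a 2-aryloxymalonate, and C4a''–C8a''–C8'' onto a 3-oxoglutarate.
- **Disconnections.** C2–C1' by Suzuki coupling of a 2-chlorochromone with an arylboronate. Ring C'' through a chalcone. Ring A'' at C4a''–C5'' and C7''–C8'' by a double Claisen condensation. O–C6'' by SN2 at the malonate sp3 carbon, so the crowded ether is never made at an arene carbon.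
- **Ring order.** Ring B is bought as 4-bromophenol. Ring A'' forms in step 2. Ring C'' follows in steps 8–9, with ring B'' coming from the aldehyde. Rings A/C are made as 2-chloro-5,7-dimethoxychromone in steps 11–12 and joined in step 13.
- **Regiochemistry.** The decarboxylated triol is symmetric, so a direct pyranone annulation could close on either ortho oxygen and give the 6''- or the 8''-aryloxy isomer. The unflanked OH (future O1'') is therefore masked, O5'' and O7'' are methylated, and only then is the ring acylated.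
- **End game.** The two peri methyl ethers (O5, O5'') and the O4''' benzyl ether are removed together in the last step.

Key step: step 2

Assumption: 5 and 7 are drawn as one tautomer each. The two labile stereocentres of 5 are left undefined because they vanish on aromatisation. The target has no stereocentre.

## Route

Step 1
Reactants: 1 4-bromophenol; 2 dimethyl 2-chloropropanedioate (dimethyl chloromalonate)
Product: 3 dimethyl 2-(4-bromophenoxy)propanedioate
Conditions: K2CO3 (1.5 equiv), acetone, reflux
Reagents that add atoms: none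
Why: Williamson-type SN2 alkylation of the phenoxide at the sp3 carbon of a doubly activated α-chloromalonate, the standard entry to 2-aryloxymalonates, with the chloride chosen over the bromide because it does not transfer positive halogen to the phenoxide.

Step 2
Reactants: 3 dimethyl 2-(4-bromophenoxy)propanedioate; 4 dimethyl 3-oxopentanedioate (dimethyl 3-oxoglutarate)
Product: 6 dimethyl 5-(4-bromophenoxy)-2,4,6-trihydroxybenzene-1,3-dicarboxylate, via open-chain Claisen adduct 5 (not isolated)
Conditions: NaOMe (3.3 equiv), MeOH, 65 °C, 4 added slowly to 3 (1.2 equiv); then MeOH distilled off against toluene, 105 °C; cold 2 M HCl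
Reagents that add atoms: none
Why: Proposed new method: one carbanion of 4 acylates an ester of 3 (intermolecular Claisen) to give 5, whose second CH2 carbanion attacks the remaining malonate ester in a 6-exo-trig Dieckmann closure, so that C4a''–C5'' and C7''–C8'' form and ring A'' closes with C6'' already bearing the aryloxy oxygen. The closest known reaction type is the alkoxide condensation of malonate esters with 3-oxoglutarate esters (and the self-condensation of sodiomalonate) to phloroglucinol di- and tricarboxylates, and 2-aryloxymalonates already serve as 1,3-bis-electrophiles toward amidines under NaOMe; new here is their use against a bis-carbanion. The cyclohexanetrione enolises at once to the phenoxide salt of 6, which takes it out of the reversible Claisen equilibria, and removal of MeOH pushes in the same direction. No stereocentre persists, since those of 5 are labile and disappear on aromatisation. The step needs C- over O-acylation and cross- over self-condensation: the 4-hydroxy-2-pyranone from O-acylation is reopened by methoxide and re-enters the equilibrium, excess base holds 4 as its enolate with the ketone masked, and slow addition of 4 to excess 3 keeps free ketone scarce. Each partner has a mirror plane and the ester alkyl groups match the alkoxide, so only one carbocycle is possible and no ester scrambling occurs.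

Step 3
Reactants: 6 dimethyl 5-(4-bromophenoxy)-2,4,6-trihydroxybenzene-1,3-dicarboxylate
Product: 8 2-(4-bromophenoxy)benzene-1,3,5-triol, via diacid 7 (not isolated)
Conditions: 2 M NaOH (aq), argon, reflux; then conc. HCl to pH 1, 80 °C
Reagents that add atoms: none
Why: Ester saponification followed by protodecarboxylation of a 2,4,6-trihydroxybenzoic-type acid, which loses CO2 readily through its β-keto-acid tautomer, while the aryl bromide and the diaryl ether are inert to aqueous base and acid and air is excluded because the triol oxidises in alkali.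

Step 4
Reactants: 8 2-(4-bromophenoxy)benzene-1,3,5-triol
Product: 9 2-(4-bromophenoxy)-5-{[tri(propan-2-yl)silyl]oxy}benzene-1,3-diol
Conditions: TIPSCl (1.0 equiv), imidazole (2.2 equiv), DMF, −20 °C to 0 °C
Reagents that add atoms: chlorotri(propan-2-yl)silane (TIPSCl), CC(C)[Si](Cl)(C(C)C)C(C)C
Why: Site-selective silylation of the least hindered phenol: the C5–OH has two ortho hydrogens whereas each of the C1/C3–OH groups sits beside the out-of-plane 4-bromophenoxy group, so the bulky silyl chloride should react fastest at C5–OH, and mis-silylated material can be returned to 8 with fluoride.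

Step 5
Reactants: 9 2-(4-bromophenoxy)-5-{[tri(propan-2-yl)silyl]oxy}benzene-1,3-diol
Product: 10 [4-(4-bromophenoxy)-3,5-dimethoxyphenoxy]tri(propan-2-yl)silane
Conditions: Me2SO4 (2.5 equiv), K2CO3 (3 equiv), acetone, reflux
Reagents that add atoms: dimethyl sulfate, COS(=O)(=O)OC
Why: Williamson O-methylation with a hard electrophile and K2CO3 in acetone, the conditions that favour O- over C-alkylation of resorcinol-type phenoxides, and the TIPS aryl ether tolerates this weak base.

Step 6
Reactants: 10 [4-(4-bromophenoxy)-3,5-dimethoxyphenoxy]tri(propan-2-yl)silane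
Product: 11 4-(4-bromophenoxy)-3,5-dimethoxyphenol
Conditions: TBAF (1.1 equiv), AcOH (1.1 equiv), THF, 0 °C
Reagents that add atoms: none
Why: Fluoride-induced cleavage of an aryl silyl ether, buffered with AcOH so that the electron-rich phenol is released in neutral form, with all other groups inert.

Step 7
Reactants: 11 4-(4-bromophenoxy)-3,5-dimethoxyphenol
Product: 12 1-[3-(4-bromophenoxy)-6-hydroxy-2,4-dimethoxyphenyl]ethan-1-one
Conditions: AcOH, BF3·OEt2 (excess), 85 °C; then H2O
Reagents that add atoms: acetic acid, CC(=O)O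
Why: Friedel–Crafts acylation (O-acetylation and Fries shift) as practised on 3,4,5-trialkoxyphenols: the two positions ortho to the OH are equivalent, the product is held as its BF2 chelate, which protects the neighbouring OMe, and the bromophenoxy ring is far less nucleophilic.

Step 8
Reactants: 12 1-[3-(4-bromophenoxy)-6-hydroxy-2,4-dimethoxyphenyl]ethan-1-one; 13 4-(benzyloxy)benzaldehyde
Product: 14 (E)-3-[4-(benzyloxy)phenyl]-1-[3-(4-bromophenoxy)-6-hydroxy-2,4-dimethoxyphenyl]prop-2-en-1-one
Conditions: KOH (50 % aq), EtOH, rt; then 1 M HCl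
Reagents that add atoms: none
Why: Claisen–Schmidt aldol condensation of a methyl ketone with a non-enolisable aldehyde, in which E1cB dehydration under equilibrating conditions gives the E-chalcone.

Step 9
Reactants: 14 (E)-3-[4-(benzyloxy)phenyl]-1-[3-(4-bromophenoxy)-6-hydroxy-2,4-dimethoxyphenyl]prop-2-en-1-one
Product: 15 2-[4-(benzyloxy)phenyl]-6-(4-bromophenoxy)-5,7-dimethoxy-4H-chromen-4-one
Conditions: I2 (10 mol %), DMSO, 130 °C
Reagents that add atoms: none
Why: Iodine-catalysed oxidative cyclisation of a 2'-hydroxychalcone (6-endo-trig oxa-Michael closure, α-iodination, loss of HI, reoxidation of HI by DMSO), and since only one phenol ortho to the ketone is free, O1''–C2'' must form from it and the aryloxy group ends at C6''.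

Step 10
Reactants: 15 2-[4-(benzyloxy)phenyl]-6-(4-bromophenoxy)-5,7-dimethoxy-4H-chromen-4-one
Product: 16 2-[4-(benzyloxy)phenyl]-5,7-dimethoxy-6-[4-(4,4,5,5-tetramethyl-1,3,2-dioxaborolan-2-yl)phenoxy]-4H-chromen-4-one
Conditions: bis(pinacolato)diboron (1.2 equiv), PdCl2(dppf) (3 mol %), KOAc (3 equiv), 1,4-dioxane, 90 °C
Reagents that add atoms: bis(pinacolato)diboron, CC1(C)OB(OC1(C)C)B1OC(C)(C)C(C)(C)O1
Why: Miyaura borylation of the only aryl halide in the molecule, with KOAc too weak a base to open the pyranone or to start homocoupling.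

Step 11
Reactants: 17 1,3,5-trimethoxybenzene; 18 3,3-dichloroprop-2-enoyl chloride
Product: 20 3,3-dichloro-1-(2-hydroxy-4,6-dimethoxyphenyl)prop-2-en-1-one, via trimethoxyphenyl dichlorovinyl ketone 19 (not isolated)
Conditions: AlCl3 (2.2 equiv) premixed with 18, CH2Cl2, 0 °C, 17 added; then rt; cold 1 M HCl
Reagents that add atoms: none
Why: Friedel–Crafts acylation of a symmetric arene followed in the same flask by chelation-directed cleavage of one ortho methyl ether by AlCl3, where the two ortho OMe groups are equivalent and the aluminium chelate slows a second cleavage.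

Step 12
Reactants: 20 3,3-dichloro-1-(2-hydroxy-4,6-dimethoxyphenyl)prop-2-en-1-one
Product: 21 2-chloro-5,7-dimethoxy-4H-chromen-4-one
Conditions: K2CO3 (1.5 equiv), acetone, rt
Reagents that add atoms: none
Why: Intramolecular vinylic substitution (6-endo-trig oxa-Michael addition, then loss of chloride), the known conversion of o-hydroxyaryl β,β-dichlorovinyl ketones into 2-chlorochromones, run without water so that the C2–Cl bond is kept.

Step 13
Reactants: 16 2-[4-(benzyloxy)phenyl]-5,7-dimethoxy-6-[4-(4,4,5,5-tetramethyl-1,3,2-dioxaborolan-2-yl)phenoxy]-4H-chromen-4-one; 21 2-chloro-5,7-dimethoxy-4H-chromen-4-one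
Product: 22 2-[4-(benzyloxy)phenyl]-6-[4-(5,7-dimethoxy-4-oxo-4H-chromen-2-yl)phenoxy]-5,7-dimethoxy-4H-chromen-4-one
Conditions: Pd(PPh3)4 (5 mol %), K3PO4 (2 equiv), 1,4-dioxane–H2O (10:1), 85 °C
Reagents that add atoms: none
Why: Suzuki–Miyaura coupling, known for 2-chlorochromones with arylboron reagents, in which the C2–Cl bond behaves as a vinylogous acyl chloride and adds readily to zerovalent palladium, forming C2–C1' and completing the second flavone.

Step 14
Reactants: 22 2-[4-(benzyloxy)phenyl]-6-[4-(5,7-dimethoxy-4-oxo-4H-chromen-2-yl)phenoxy]-5,7-dimethoxy-4H-chromen-4-one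
Product: 23 5-hydroxy-6-[4-(5-hydroxy-7-methoxy-4-oxo-4H-chromen-2-yl)phenoxy]-2-(4-hydroxyphenyl)-7-methoxy-4H-chromen-4-one (CNP0251572.0)
Conditions: BCl3 (8 equiv), pentamethylbenzene (3 equiv), CH2Cl2, −78 °C to rt; then 1 M HCl
Reagents that add atoms: none
Why: Lewis-acid ether cleavage in which BCl3 binds each C4 carbonyl and removes only the peri 5- and 5''-methyl groups through six-membered chelates and also cleaves the benzyl ether with pentamethylbenzene as cation trap, while the unchelated 7- and 7''-methyl ethers and the diaryl ether should stay.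

## Compound list

1 | 4-bromophenol | Oc1ccc(Br)cc1 | starting material
2 | dimethyl 2-chloropropanedioate | COC(=O)C(Cl)C(=O)OC | starting material
3 | dimethyl 2-(4-bromophenoxy)propanedioate | COC(=O)C(Oc1ccc(Br)cc1)C(=O)OC | intermediate
4 | dimethyl 3-oxopentanedioate | COC(=O)CC(=O)CC(=O)OC | starting material
5 | dimethyl 2-(4-bromophenoxy)-4-(methoxycarbonyl)-3,5-dioxoheptanedioate (not isolated) | COC(=O)CC(=O)C(C(=O)OC)C(=O)C(Oc1ccc(Br)cc1)C(=O)OC | intermediate
6 | dimethyl 5-(4-bromophenoxy)-2,4,6-trihydroxybenzene-1,3-dicarboxylate | COC(=O)c1c(O)c(C(=O)OC)c(O)c(Oc2ccc(Br)cc2)c1O | intermediate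
7 | 5-(4-bromophenoxy)-2,4,6-trihydroxybenzene-1,3-dicarboxylic acid (not isolated) | OC(=O)c1c(O)c(C(=O)O)c(O)c(Oc2ccc(Br)cc2)c1O | intermediate
8 | 2-(4-bromophenoxy)benzene-1,3,5-triol | Oc1cc(O)c(Oc2ccc(Br)cc2)c(O)c1 | intermediate
9 | 2-(4-bromophenoxy)-5-{[tri(propan-2-yl)silyl]oxy}benzene-1,3-diol | CC(C)[Si](Oc1cc(O)c(Oc2ccc(Br)cc2)c(O)c1)(C(C)C)C(C)C | intermediate
10 | [4-(4-bromophenoxy)-3,5-dimethoxyphenoxy]tri(propan-2-yl)silane | COc1cc(O[Si](C(C)C)(C(C)C)C(C)C)cc(OC)c1Oc1ccc(Br)cc1 | intermediate
11 | 4-(4-bromophenoxy)-3,5-dimethoxyphenol | COc1cc(O)cc(OC)c1Oc1ccc(Br)cc1 | intermediate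
12 | 1-[3-(4-bromophenoxy)-6-hydroxy-2,4-dimethoxyphenyl]ethan-1-one | CC(=O)c1c(O)cc(OC)c(Oc2ccc(Br)cc2)c1OC | intermediate
13 | 4-(benzyloxy)benzaldehyde | O=Cc1ccc(OCc2ccccc2)cc1 | starting material
14 | (E)-3-[4-(benzyloxy)phenyl]-1-[3-(4-bromophenoxy)-6-hydroxy-2,4-dimethoxyphenyl]prop-2-en-1-one | COc1cc(O)c(C(=O)/C=C/c2ccc(OCc3ccccc3)cc2)c(OC)c1Oc1ccc(Br)cc1 | intermediate
15 | 2-[4-(benzyloxy)phenyl]-6-(4-bromophenoxy)-5,7-dimethoxy-4H-chromen-4-one | COc1cc2oc(-c3ccc(OCc4ccccc4)cc3)cc(=O)c2c(OC)c1Oc1ccc(Br)cc1 | intermediate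
16 | 2-[4-(benzyloxy)phenyl]-5,7-dimethoxy-6-[4-(4,4,5,5-tetramethyl-1,3,2-dioxaborolan-2-yl)phenoxy]-4H-chromen-4-one | COc1cc2oc(-c3ccc(OCc4ccccc4)cc3)cc(=O)c2c(OC)c1Oc1ccc(B2OC(C)(C)C(C)(C)O2)cc1 | intermediate
17 | 1,3,5-trimethoxybenzene | COc1cc(OC)cc(OC)c1 | starting material
18 | 3,3-dichloroprop-2-enoyl chloride | O=C(Cl)C=C(Cl)Cl | starting material
19 | 3,3-dichloro-1-(2,4,6-trimethoxyphenyl)prop-2-en-1-one (not isolated) | COc1cc(OC)c(C(=O)C=C(Cl)Cl)c(OC)c1 | intermediate
20 | 3,3-dichloro-1-(2-hydroxy-4,6-dimethoxyphenyl)prop-2-en-1-one | COc1cc(O)c(C(=O)C=C(Cl)Cl)c(OC)c1 | intermediate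
21 | 2-chloro-5,7-dimethoxy-4H-chromen-4-one | COc1cc(OC)c2c(=O)cc(Cl)oc2c1 | intermediate
22 | 2-[4-(benzyloxy)phenyl]-6-[4-(5,7-dimethoxy-4-oxo-4H-chromen-2-yl)phenoxy]-5,7-dimethoxy-4H-chromen-4-one | COc1cc(OC)c2c(=O)cc(-c3ccc(Oc4c(OC)cc5oc(-c6ccc(OCc7ccccc7)cc6)cc(=O)c5c4OC)cc3)oc2c1 | intermediate
23 | 5-hydroxy-6-[4-(5-hydroxy-7-methoxy-4-oxo-4H-chromen-2-yl)phenoxy]-2-(4-hydroxyphenyl)-7-methoxy-4H-chromen-4-one | COc1cc(O)c2c(=O)cc(-c3ccc(Oc4c(OC)cc5oc(-c6ccc(O)cc6)cc(=O)c5c4O)cc3)oc2c1 | target

Total step count: 14. Longest linear sequence: 12 (steps 1–10, 13, 14).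

## Steps most likely to fail

**1. Step 2.**
- What may go wrong: 4 may self-condense through its ketone faster than it is acylated. The partly enolised, α-branched malonate may react too slowly. The sequence may also stall after O-acylation.
- Fallback (known chemistry): it sets out from 17 and rejoins at 8, so ring A'' is taken as a bought arene and the ether is made by O-arylation of a phenol.
- Compound 17 is lithiated (n-BuLi, THF, 0 °C), treated with B(OMe)3 and oxidised (H2O2, NaOH) to 2,4,6-trimethoxyphenol F1.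
- The potassium salt of F1 (t-BuOK, THF, 40 °C) is arylated with bis(4-bromophenyl)iodonium triflate. This metal-free ligand coupling tolerates 2,6-disubstituted phenols and aryl bromides, and gives 2-(4-bromophenoxy)-1,3,5-trimethoxybenzene F2.
- BBr3 (CH2Cl2, −78 °C to rt) then cleaves the three methyl ethers, leaves the diaryl ether and delivers 8.

**2. Step 4.**
- What may go wrong: poor discrimination between the unflanked and the two flanked hydroxyl groups, and over-silylation.
- Fallback: it sets out from 8 and rejoins at 12. The oxygens are differentiated only after C-acylation, through the ketone chelate, as is familiar for 3-substituted phloroacetophenones.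
- Compound 8 is acetylated (AcOH, BF3·OEt2, 80 °C) to 1-[3-(4-bromophenoxy)-2,4,6-trihydroxyphenyl]ethan-1-one F3.
- MOMCl (2.1 equiv) with i-Pr2NEt in CH2Cl2 at 0 °C protects the para OH and the less hindered ortho OH. The OH wedged between acetyl and aryloxy stays in the chelate, giving 1-[3-(4-bromophenoxy)-2-hydroxy-4,6-bis(methoxymethoxy)phenyl]ethan-1-one F4.
- Forcing methylation (Me2SO4, K2CO3, acetone, reflux) gives 1-[3-(4-bromophenoxy)-2-methoxy-4,6-bis(methoxymethoxy)phenyl]ethan-1-one F5.
- HCl in MeOH (50 °C) releases 1-[3-(4-bromophenoxy)-4,6-dihydroxy-2-methoxyphenyl]ethan-1-one F6.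
- One equivalent of Me2SO4 with K2CO3 in acetone methylates the unchelated para OH and gives 12.

**3. Step 13.**
- What may go wrong: hydrolysis or substitution of the C2–Cl bond by the aqueous base before oxidative addition, and protodeboronation of 16.
- Fallback: it sets out from 16 and rejoins at 22. It replaces cross-coupling by conjugate addition and dehydrogenation, and also makes steps 11–12 unnecessary.
- Compound 16 is cleaved with NaIO4 and NH4OAc (acetone–H2O, rt) to the boronic acid {4-[(2-[4-(benzyloxy)phenyl]-5,7-dimethoxy-4-oxo-4H-chromen-6-yl)oxy]phenyl}boronic acid F7.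
- Commercial 2'-hydroxy-4',6'-dimethoxyacetophenone and DMF dimethyl acetal (toluene, 100 °C) give the enaminone (E)-3-(dimethylamino)-1-(2-hydroxy-4,6-dimethoxyphenyl)prop-2-en-1-one F8.
- HCl in CH2Cl2 closes F8 to 5,7-dimethoxy-4H-chromen-4-one F9.
- Addition of F7 to F9 under catalysis by divalent palladium (Pd(OCOCF3)2, 2,2'-bipyridine, AcOH–THF–H2O, 60 °C) gives the racemic flavanone F10.
- I2 (cat.) in DMSO at 130 °C dehydrogenates F10 to 22.

## Further compounds

F1 | step 2 | 2,4,6-trimethoxyphenol | COc1cc(OC)c(O)c(OC)c1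
F2 | step 2 | 2-(4-bromophenoxy)-1,3,5-trimethoxybenzene | COc1cc(OC)c(Oc2ccc(Br)cc2)c(OC)c1
F3 | step 4 | 1-[3-(4-bromophenoxy)-2,4,6-trihydroxyphenyl]ethan-1-one | CC(=O)c1c(O)cc(O)c(Oc2ccc(Br)cc2)c1O
F4 | step 4 | 1-[3-(4-bromophenoxy)-2-hydroxy-4,6-bis(methoxymethoxy)phenyl]ethan-1-one | CC(=O)c1c(OCOC)cc(OCOC)c(Oc2ccc(Br)cc2)c1O
F5 | step 4 | 1-[3-(4-bromophenoxy)-2-methoxy-4,6-bis(methoxymethoxy)phenyl]ethan-1-one | CC(=O)c1c(OCOC)cc(OCOC)c(Oc2ccc(Br)cc2)c1OC
F6 | step 4 | 1-[3-(4-bromophenoxy)-4,6-dihydroxy-2-methoxyphenyl]ethan-1-one | CC(=O)c1c(O)cc(O)c(Oc2ccc(Br)cc2)c1OC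
F7 | step 13 | {4-[(2-[4-(benzyloxy)phenyl]-5,7-dimethoxy-4-oxo-4H-chromen-6-yl)oxy]phenyl}boronic acid | COc1cc2oc(-c3ccc(OCc4ccccc4)cc3)cc(=O)c2c(OC)c1Oc1ccc(B(O)O)cc1
F8 | step 13 | (E)-3-(dimethylamino)-1-(2-hydroxy-4,6-dimethoxyphenyl)prop-2-en-1-one | COc1cc(O)c(C(=O)/C=C/N(C)C)c(OC)c1
F9 | step 13 | 5,7-dimethoxy-4H-chromen-4-one | COc1cc(OC)c2c(=O)ccoc2c1
F10 | step 13 | 2-[4-(benzyloxy)phenyl]-6-[4-(5,7-dimethoxy-4-oxochroman-2-yl)phenoxy]-5,7-dimethoxy-4H-chromen-4-one (racemic) | COc1cc(OC)c2C(=O)CC(c3ccc(Oc4c(OC)cc5oc(-c6ccc(OCc7ccccc7)cc6)cc(=O)c5c4OC)cc3)Oc2c1
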